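**Strategy.** The ester carbonyl–aryl bond is formed by adding a 4-(THP-oxy)phenyllithium to the C=O of a six-membered cyclic carbonate that bridges the tertiary O4 on the cyclopentane ring and O6 on the cycloheptane ring, the two oxygens that flank ring-fusion carbon C5. This one operation makes the aryl–C(=O) bond, releases the 4-OH and leaves the aroyl group on O6 alone. Its precursor is a tricyclic 8α,9α-epoxy carbonate without ester or free hydroxyl. The daucane core comes from (S)-terpinen-4-ol (C4 stereocentre and ten carbons) by ozonolysis/aldol ring contraction, allylboration/oxy-Cope, chelation-controlled methallylation and ring-closing metathesis.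

Key step: step 11

**Remarks on the chemistry (assumptions)**
- Daucane numbering is used: C1 (quaternary, CH3-15), C2, C3, C4 (OH, iPr), C5 (ring-fusion H), C6 (ester O), C7, C8 (CH3-14, OH), C9 (OH), C10. The five-membered ring is C1–C5; the seven-membered ring is C1, C5–C10. β is the face of CH3-15, α the face of H-5.
- (S)-Terpinen-4-ol (the dextrorotatory enantiomer) is assumed to be used as a single enantiomer.
- The THP acetal carbon of 16–18 is stereorandom; it is removed in step 12.

**Step 1**
Reactants: 1 (S)-terpinen-4-ol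
Product: 2 (S)-terpinen-4-yl triethylsilyl ether
Conditions: TESOTf, 2,6-lutidine, CH2Cl2, −78 → 0 °C
Reagents that add atoms: triethylsilyl triflate, CC[Si](CC)(CC)OS(=O)(=O)C(F)(F)F
Why: Silyl triflate/lutidine silylation of the hindered tertiary alcohol masks O4 so that the β-oxygenated aldehyde of step 2 cannot lose water under aldol conditions; the C4 stereocentre comes unchanged from the chiral pool.

**Step 2**
Reactants: 2 (S)-terpinen-4-yl triethylsilyl ether
Product: 4 (3S)-6-oxo-3-(propan-2-yl)-3-(triethylsilyloxy)heptanal, via ozonide 3 (not isolated)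
Conditions: O3, CH2Cl2, −78 °C; then Me2S, −78 → 23 °C
Reagents that add atoms: ozone, [O-][O+]=O
Why: Ozonolysis with reductive work-up cleaves the only C=C to a methyl ketone (future C1 and CH3-15) and an aldehyde (future C6) and does not touch C4.

**Step 3**
Reactants: 4 (3S)-6-oxo-3-(propan-2-yl)-3-(triethylsilyloxy)heptanal
Product: 5 (5R)-2-methyl-5-(propan-2-yl)-5-(triethylsilyloxy)cyclopent-1-ene-1-carbaldehyde
Conditions: piperidine (0.3 equiv), AcOH (0.3 equiv), benzene, 60 °C
Reagents that add atoms: none
Why: Amine–acid catalysed intramolecular aldol condensation, in which the enamine of the aldehyde closes onto the methyl ketone (5-enolexo) and dehydration gives the conjugated cyclopentenecarbaldehyde, the known ring contraction of keto aldehydes derived from 1-methylcyclohexenes; no stereocentre is formed.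

**Step 4**
Reactants: 5 (5R)-2-methyl-5-(propan-2-yl)-5-(triethylsilyloxy)cyclopent-1-ene-1-carbaldehyde
Product: 7 (1S)-1-[(5R)-2-methyl-5-(propan-2-yl)-5-(triethylsilyloxy)cyclopent-1-en-1-yl]but-3-en-1-ol, via borinate ester 6 (not isolated)
Conditions: (−)-Ipc2B(allyl), Et2O, −78 → −20 °C; then NaOH, H2O2, 0 → 23 °C
Reagents that add atoms: (−)-B-allyldiisopinocampheylborane, C=CCB([C@@H]1C[C@@H]2C[C@H]([C@H]1C)C2(C)C)[C@@H]1C[C@@H]2C[C@H]([C@H]1C)C2(C)C
Why: Brown allylboration through a closed chair transition state, in which the isopinocampheyl groups derived from (+)-α-pinene should override the substrate and deliver allyl to the aldehyde face that gives the (S)-carbinol, a relay stereocentre that is consumed in step 6.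

**Step 5**
Reactants: 7 (1S)-1-[(5R)-2-methyl-5-(propan-2-yl)-5-(triethylsilyloxy)cyclopent-1-en-1-yl]but-3-en-1-ol
Product: 8 (1R)-2-[(1S)-1-hydroxybut-3-en-1-yl]-3-methyl-1-(propan-2-yl)cyclopent-2-en-1-ol
Conditions: TBAF, THF, 23 → 40 °C
Reagents that add atoms: none
Why: Fluoride-induced Si–O cleavage frees the tertiary 4-OH, which is needed as a metal-binding site in steps 6 and 7; no stereocentre is affected.

**Step 6**
Reactants: 8 (1R)-2-[(1S)-1-hydroxybut-3-en-1-yl]-3-methyl-1-(propan-2-yl)cyclopent-2-en-1-ol
Product: 10 (1R,2R,5R)-5-hydroxy-2-methyl-5-(propan-2-yl)-2-(prop-2-en-1-yl)cyclopentane-1-carbaldehyde, via dipotassium enolate 9 (not isolated)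
Conditions: KHMDS (2.3 equiv), THF, 0 → 60 °C (no crown ether); inverse quench into AcOH/THF, −78 °C; crude aldehyde with Et3N, CH2Cl2, 23 °C
Reagents that add atoms: none
Why: Anionic oxy-Cope rearrangement ([3,3]) through a chair in which K+ bridges the C4 and C6 alkoxides, so that O6 lies anti to C1 and only H6 meets the C1 methyl; with the (S)-carbinol this places the allyl chain under the α face and should make C1 quaternary with allyl cis to iPr and CH3 cis to O4, and C5 is then set under thermodynamic control (CHO cis to OH and CH3, away from iPr and allyl, hydrogen-bonded to the 4-OH).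

**Step 7**
Reactants: 10 (1R,2R,5R)-5-hydroxy-2-methyl-5-(propan-2-yl)-2-(prop-2-en-1-yl)cyclopentane-1-carbaldehyde
Product: 11 (1R,2S,3R)-2-[(1S)-1-hydroxy-3-methylbut-3-en-1-yl]-3-methyl-1-(propan-2-yl)-3-(prop-2-en-1-yl)cyclopentan-1-ol
Conditions: 2-methylallylmagnesium chloride (2.5 equiv), THF, −78 °C; NH4Cl (aq)
Reagents that add atoms: 2-methylallylmagnesium chloride, CC(=C)C[Mg]Cl
Why: Chelation-controlled Grignard addition, in which the magnesium alkoxide of O4 holds the formyl oxygen syn to C4 in a six-membered chelate and the methallyl group attacks the carbonyl face that points away from the cyclopentane (the side of H5), which should set C6 as in the target (6S, oxygen α).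

**Step 8**
Reactants: 11 (1R,2S,3R)-2-[(1S)-1-hydroxy-3-methylbut-3-en-1-yl]-3-methyl-1-(propan-2-yl)-3-(prop-2-en-1-yl)cyclopentan-1-ol
Product: 12 jaeschkeanadiol (trans-dauc-8-ene-4β,6α-diol)
Conditions: Grubbs second-generation catalyst (5 mol%), CH2Cl2 (5 mM), 40 °C
Reagents that add atoms: none
Why: Ring-closing metathesis of the monosubstituted and the 1,1-disubstituted alkene closes the seven-membered ring as the trisubstituted C8=C9 olefin with loss of ethene; the trans ring fusion is already fixed at C1 and C5.

**Step 9**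
Reactants: 12 jaeschkeanadiol
Product: 13 8α,9α-epoxy-trans-daucane-4β,6α-diol
Conditions: VO(acac)2 (5 mol%), t-BuOOH, CH2Cl2, 0 → 23 °C
Reagents that add atoms: tert-butyl hydroperoxide, CC(C)(C)OO
Why: Vanadium-catalysed hydroxyl-directed epoxidation, in which the homoallylic 6α-OH binds the vanadium peroxide and delivers oxygen to the α face of C8=C9, the face that is also remote from the angular CH3 on C1.

**Step 10**
Reactants: 13 8α,9α-epoxy-trans-daucane-4β,6α-diol
Product: 15 8α,9α-epoxy-trans-daucane-4β,6α-diyl cyclic carbonate, via imidazolide 14 (not isolated)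
Conditions: CDI, THF, 23 °C; then NaH, 0 → 23 °C
Reagents that add atoms: 1,1'-carbonyldiimidazole, O=C(n1ccnc1)n1ccnc1
Why: Carbonylation of a 1,3-diol with CDI, in which the secondary 6-OH is acylated first and the tertiary 4-alkoxide then closes the six-membered carbonate, possible because O4 and O6 sit within about 2.5–2.8 Å of each other; all stereocentres keep their C–O bonds.

**Step 11**
Reactants: 15 8α,9α-epoxy-trans-daucane-4β,6α-diyl cyclic carbonate; 16 2-(4-bromophenoxy)tetrahydro-2H-pyran
Product: 18 8α,9α-epoxy-4β-hydroxy-trans-daucan-6α-yl 4-(tetrahydro-2H-pyran-2-yloxy)benzoate, via aryllithium 17 (not isolated)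
Conditions: 16 (2.2 equiv), n-BuLi (2.1 equiv), THF, −78 °C; then 15, THF, −78 °C; NH4Cl (aq), −78 °C
Reagents that add atoms: none
Why: Bromine–lithium exchange on 16 gives aryllithium 17, which adds to the carbonate C=O of 15 to give a lithium hemiorthoester that collapses with cleavage of the C(=O)–O4 bond, so the new aryl–carbonyl bond ends up in the O6 ester and O4 leaves as the tertiary alkoxide. The closest known reaction type is the opening of cyclic diol carbonates by organolithium reagents to hydroxy monoesters, established for carbonates of secondary/tertiary diols in complex polyols. No ring is closed (the carbonate ring is opened) and no stereocentre is formed or touched, since C4 and C6 keep their C–O bonds. The step needs regioselective collapse and mono-addition: expulsion of the crowded tertiary O4 (flanked by iPr and the ring fusion) relieves strain and leaves the acyl group on the less hindered secondary O6, which is also the thermodynamic site should the alkoxide re-close, and at −78 °C the resulting ester is hindered, flanked by the lithium alkoxide and deactivated by the para-alkoxy donor against a second addition. The trisubstituted epoxide and the THP acetal should be inert to the aryllithium at this temperature, and 15 carries no acidic hydrogen.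

**Step 12**
Reactants: 18 8α,9α-epoxy-4β-hydroxy-trans-daucan-6α-yl 4-(tetrahydro-2H-pyran-2-yloxy)benzoate
Product: 20 4β,8β,9α-trihydroxy-trans-daucan-6α-yl 4-hydroxybenzoate (CNP0197754.1), via epoxy phenol 19 (not isolated)
Conditions: HClO4 (0.1 M), THF/H2O 3:1, 0 → 23 °C
Reagents that add atoms: water, O
Why: Acid-catalysed epoxide hydrolysis with anti opening, in which water attacks the protonated epoxide at the tertiary C8 from the β face with inversion while C9 keeps its α oxygen, which should give the trans 8β,9α-diol, and the same acid hydrolyses the aryl THP acetal.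

**Compound list**
1 | (S)-terpinen-4-ol, (1S)-4-methyl-1-(propan-2-yl)cyclohex-3-en-1-ol | CC(C)[C@]1(O)CCC(C)=CC1 | starting material
2 | (S)-terpinen-4-yl triethylsilyl ether | CC(C)[C@]1(O[Si](CC)(CC)CC)CCC(C)=CC1 | intermediate
3 | secondary ozonide (1,2,4-trioxolane) of 2 | CC(C)[C@]1(O[Si](CC)(CC)CC)CCC2(C)OOC(C1)O2 | intermediate
4 | (3S)-6-oxo-3-(propan-2-yl)-3-(triethylsilyloxy)heptanal | CC(C)[C@](O[Si](CC)(CC)CC)(CCC(C)=O)CC=O | intermediate
5 | (5R)-2-methyl-5-(propan-2-yl)-5-(triethylsilyloxy)cyclopent-1-ene-1-carbaldehyde | CC(C)[C@]1(O[Si](CC)(CC)CC)CCC(C)=C1C=O | intermediate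
6 | diisopinocampheylborinate ester of 7 | CC(C)[C@]1(O[Si](CC)(CC)CC)CCC(C)=C1[C@@H](OB([C@@H]2C[C@@H]3C[C@H]([C@H]2C)C3(C)C)[C@@H]2C[C@@H]3C[C@H]([C@H]2C)C3(C)C)CC=C | intermediate
7 | (1S)-1-[(5R)-2-methyl-5-(propan-2-yl)-5-(triethylsilyloxy)cyclopent-1-en-1-yl]but-3-en-1-ol | CC(C)[C@]1(O[Si](CC)(CC)CC)CCC(C)=C1[C@@H](O)CC=C | intermediate
8 | (1R)-2-[(1S)-1-hydroxybut-3-en-1-yl]-3-methyl-1-(propan-2-yl)cyclopent-2-en-1-ol | CC(C)[C@]1(O)CCC(C)=C1[C@@H](O)CC=C | intermediate
9 | dipotassium alkoxide enolate of 10 (C1 allyl α, CH3 β) | CC(C)[C@]1([O-])CC[C@](C)(CC=C)C1=C[O-].[K+].[K+] | intermediate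
10 | (1R,2R,5R)-5-hydroxy-2-methyl-5-(propan-2-yl)-2-(prop-2-en-1-yl)cyclopentane-1-carbaldehyde (CHO cis to OH and CH3) | CC(C)[C@]1(O)CC[C@](C)(CC=C)[C@H]1C=O | intermediate
11 | (1R,2S,3R)-2-[(1S)-1-hydroxy-3-methylbut-3-en-1-yl]-3-methyl-1-(propan-2-yl)-3-(prop-2-en-1-yl)cyclopentan-1-ol | CC(C)[C@]1(O)CC[C@]2(C)CC=C(C)C[C@H](O)[C@H]21 is formed from it in step 8; 11 itself: CC(C)[C@]1(O)CC[C@](C)(CC=C)[C@H]1[C@@H](O)CC(C)=C | intermediate
12 | jaeschkeanadiol, trans-dauc-8-ene-4β,6α-diol (CH3-15 β, H-5 α) | CC(C)[C@]1(O)CC[C@]2(C)CC=C(C)C[C@H](O)[C@H]21 | intermediate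
13 | 8α,9α-epoxy-trans-daucane-4β,6α-diol | CC(C)[C@]1(O)CC[C@]2(C)C[C@@H]3O[C@]3(C)C[C@H](O)[C@H]21 | intermediate
14 | 8α,9α-epoxy-4β-hydroxy-trans-daucan-6α-yl imidazole-1-carboxylate | CC(C)[C@]1(O)CC[C@]2(C)C[C@@H]3O[C@]3(C)C[C@H](OC(=O)n4ccnc4)[C@H]21 | intermediate
15 | 8α,9α-epoxy-trans-daucane-4β,6α-diyl cyclic carbonate | CC(C)[C@]1(OC(=O)O5)CC[C@]2(C)C[C@@H]3O[C@]3(C)C[C@H]5[C@H]21 | intermediate
16 | 2-(4-bromophenoxy)tetrahydro-2H-pyran (racemic) | Brc1ccc(OC2CCCCO2)cc1 | starting material
17 | 4-(tetrahydro-2H-pyran-2-yloxy)phenyllithium | [Li]c1ccc(OC2CCCCO2)cc1 | intermediate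
18 | 8α,9α-epoxy-4β-hydroxy-trans-daucan-6α-yl 4-(tetrahydro-2H-pyran-2-yloxy)benzoate (both acetal epimers) | CC(C)[C@]1(O)CC[C@]2(C)C[C@@H]3O[C@]3(C)C[C@H](OC(=O)c4ccc(OC5CCCCO5)cc4)[C@H]21 | intermediate
19 | 8α,9α-epoxy-4β-hydroxy-trans-daucan-6α-yl 4-hydroxybenzoate | CC(C)[C@]1(O)CC[C@]2(C)C[C@@H]3O[C@]3(C)C[C@H](OC(=O)c4ccc(O)cc4)[C@H]21 | intermediate
20 | 4β,8β,9α-trihydroxy-trans-daucan-6α-yl 4-hydroxybenzoate (CNP0197754.1) | CC(C)[C@]1(O)CC[C@]2(C)C[C@H](O)[C@@](C)(O)C[C@H](OC(=O)c3ccc(O)cc3)[C@H]21 | target

**Step count and sequence**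
Total steps: 12. Longest linear sequence: 12 steps (1 → 20); 16 is used as purchased.

**Steps most likely to fail**

Step 6. The allyl group may travel across the wrong face of C5=C1 if the potassium bridge between O4 and O6 is lost or a boat pathway competes. The alkoxide may also fragment by retro-allylation instead of rearranging. During the C5 equilibration the β-hydroxy aldehyde may lose water or open by retro-aldol cleavage. The fallback sets out from 5 and avoids both the C6 relay and the dianion. A copper-mediated conjugate allylation (allylmagnesium bromide, CuBr·SMe2, TMSCl, THF, −78 °C) is used, in which the cuprate is expected to approach C1 from the α face, opposite the pseudo-axial OSiEt3 group. It gives the trimethylsilyl enol ether of the TES-protected 1,4-adduct F1. TBAF buffered with AcOH then removes both silyl groups, the formyl group settles cis to the 4-OH, and the route is rejoined at 10.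

Step 11. The tetrahedral adduct may collapse toward the tertiary O4 ester, or a second aryllithium may add to the newly formed ester and strip the acyl group as a diaryl ketone or carbinol. The fallback sets out from 13 and comes back at 18, skipping step 10. It is a Pd-catalysed alkoxycarbonylation of aryl bromide 16 under CO (Pd(OAc)2, Xantphos, CO 1 atm, Et3N, toluene, 80 °C) with the secondary 6-OH of 13 as the nucleophile. The aryl–C(=O) bond is then made by CO insertion into the aryl–palladium bond and only the unhindered secondary hydroxyl can capture the acyl-palladium, so neither a regiochemical choice nor a second addition exists. This fallback makes no new compound (F0).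

Step 7. Chelation may be too weak to control the carbonyl face (poor facial selectivity at C6), and the basic Grignard reagent may enolise the aldehyde or trigger retro-aldol opening. The fallback sets out from 10 and comes back at 11. The Grignard adduct is taken on as the mixture of 11 and its C6 epimer F2, and oxidised with Dess–Martin periodinane (NaHCO3 buffer) to the β-hydroxy ketone F3. F3 is reduced with Me4NBH(OAc)3 (MeCN/AcOH, −20 °C). The borohydride bound to O4 delivers hydride to C6 from the side of O4 (hydroxyl-directed Evans–Saksena reduction), which should give 11 alone.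

**Further compounds**
F1 | step 6 | trimethylsilyl enol ether of (2R,5R)-2-methyl-5-(propan-2-yl)-2-(prop-2-en-1-yl)-5-(triethylsilyloxy)cyclopentane-1-carbaldehyde | CC(C)[C@]1(O[Si](CC)(CC)CC)CC[C@](C)(CC=C)C1=CO[Si](C)(C)C
F0 | step 11 | none | none
F2 | step 7 | C6 epimer of 11, (1R,2S,3R)-2-[(1R)-1-hydroxy-3-methylbut-3-en-1-yl]-3-methyl-1-(propan-2-yl)-3-(prop-2-en-1-yl)cyclopentan-1-ol | CC(C)[C@]1(O)CC[C@](C)(CC=C)[C@H]1[C@H](O)CC(C)=C
F3 | step 7 | 1-[(1R,2R,5R)-5-hydroxy-2-methyl-5-(propan-2-yl)-2-(prop-2-en-1-yl)cyclopentyl]-3-methylbut-3-en-1-one | CC(C)[C@]1(O)CC[C@](C)(CC=C)[C@H]1C(=O)CC(C)=C
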